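## Retrosynthetic overview

1. The target is cut at the pyran ring. An enantioselective dehydrative chromenylation joins 2,3-dimethylhydroquinone to a (2Z,6E,10E)-12-oxo trienoic acid and sets C2.
2. The enal acid comes from the allylic alcohol acid by oxidation, and that from an acetate/methyl ester by one global saponification.
3. The (Z)-trisubstituted enoate is cut by a Still–Gennari olefination into a C12 acetoxy aldehyde and an α-homoprenyl bis(trifluoroethyl) phosphonate.
4. The aldehyde comes from geranyl acetate by allylic oxidation of the (E)-methyl group, bromination and a two-carbon aza-enolate alkylation.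
5. Ring order: the benzene ring is bought with the hydroquinone. The pyran ring is the only ring formed, in the last step.

Assumption: read from the SMILES, the target is (S) at chromene C2 with a (2Z) acid alkene and a (6E) chain alkene; geometrically pure (E)-geranyl acetate is used.

## Route

**Step 1**
Reactants: 1 geranyl acetate [(2E)-3,7-dimethylocta-2,6-dien-1-yl acetate]
Product: 2 (2E,6E)-8-hydroxy-3,7-dimethylocta-2,6-dien-1-yl acetate
Conditions: SeO2 (0.1 equiv), t-BuOOH (70% aq., 3 equiv), salicylic acid (0.1 equiv), CH2Cl2, rt, 30 h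
Reagents that add atoms: selenium dioxide, O=[Se]=O (delivers the oxygen, catalytic); tert-butyl hydroperoxide, CC(C)(C)OO (re-oxidant, ultimate oxygen source)
Why: Selenium dioxide allylic oxidation (ene reaction then [2,3]-sigmatropic shift) hydroxylates the (E)-methyl group of the electron-richer terminal alkene, leaves the acetate-deactivated 2,3-alkene alone and forms no stereocentre.

**Step 2**
Reactants: 2 (2E,6E)-8-hydroxy-3,7-dimethylocta-2,6-dien-1-yl acetate
Product: 3 (2E,6E)-8-bromo-3,7-dimethylocta-2,6-dien-1-yl acetate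
Conditions: CBr4, PPh3, CH2Cl2, 0 °C, 1 h
Reagents that add atoms: carbon tetrabromide, BrC(Br)(Br)Br
Why: Appel bromination, an SN2 displacement of the oxyphosphonium of a primary allylic alcohol under neutral conditions, keeps the acetate and both (E)-alkenes.

**Step 3**
Reactants: 3 (2E,6E)-8-bromo-3,7-dimethylocta-2,6-dien-1-yl acetate; 4 N-tert-butylacetaldimine (N-ethylidene-2-methylpropan-2-amine)
Product: 6 (2E,6E)-3,7-dimethyl-10-oxodeca-2,6-dien-1-yl acetate, via alkylated N-tert-butyl imine 5 (not isolated)
Conditions: 4, LiN(i-Pr)2 (1.1 equiv), THF, 0 °C, 30 min; then 3, −78 °C, 2 h (aza-enolate added to the bromide); then aq. tartaric acid, 0 °C → rt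
Reagents that add atoms: water, O
Why: Metalloenamine (aza-enolate, Stork-type) alkylation: the lithiated imine displaces the primary allylic bromide by SN2 at −78 °C without allylic transposition and faster than it attacks the acetate, and mild aqueous acid hydrolyses imine 5 to the two-carbon-homologated aldehyde.

**Step 4**
Reactants: 7 methyl bis(2,2,2-trifluoroethyl)phosphonoacetate; 8 5-bromo-2-methylpent-2-ene
Product: 9 methyl 2-[bis(2,2,2-trifluoroethoxy)phosphoryl]-6-methylhept-5-enoate
Conditions: NaH (1.05 equiv), DMF, 0 °C; then 8, n-Bu4NI (cat.), 50 °C, 16 h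
Reagents that add atoms: none
Why: C-alkylation of the stabilised phosphonoacetate anion by a primary bromide (SN2 with iodide catalysis); the new α-carbon is racemic and configurationally labile and becomes sp2 again in step 5.

**Step 5**
Reactants: 6 (2E,6E)-3,7-dimethyl-10-oxodeca-2,6-dien-1-yl acetate; 9 methyl 2-[bis(2,2,2-trifluoroethoxy)phosphoryl]-6-methylhept-5-enoate
Product: 10 methyl (2Z,6E,10E)-12-acetoxy-6,10-dimethyl-2-(4-methylpent-3-en-1-yl)dodeca-2,6,10-trienoate
Conditions: 9 (1.2 equiv), KN(SiMe3)2 (1.15 equiv), 18-crown-6 (3 equiv), THF, −78 °C; then 6, −78 °C, 2 h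
Reagents that add atoms: none
Why: Still–Gennari variant of the Horner–Wadsworth–Emmons olefination: the electron-poor phosphonate with a crown-separated potassium ion eliminates fast from the kinetic adduct and gives the (2Z)-enoate (chain cis to the ester); the acetate and (E)-alkenes are inert at −78 °C.

**Step 6**
Reactants: 10 methyl (2Z,6E,10E)-12-acetoxy-6,10-dimethyl-2-(4-methylpent-3-en-1-yl)dodeca-2,6,10-trienoate
Product: 11 (2Z,6E,10E)-12-hydroxy-6,10-dimethyl-2-(4-methylpent-3-en-1-yl)dodeca-2,6,10-trienoic acid
Conditions: LiOH·H2O (8 equiv), THF/MeOH/H2O 3:1:1, 50 °C, 16 h; then 1 M HCl to pH 3–4, 0 °C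
Reagents that add atoms: lithium hydroxide, [Li+].[OH-]; water, O
Why: Saponification (addition–elimination at both ester carbonyls) removes the allylic acetate and the hindered conjugated methyl ester in one operation on a robust intermediate, without touching alkene geometry.

**Step 7**
Reactants: 11 (2Z,6E,10E)-12-hydroxy-6,10-dimethyl-2-(4-methylpent-3-en-1-yl)dodeca-2,6,10-trienoic acid
Product: 12 (2Z,6E,10E)-6,10-dimethyl-2-(4-methylpent-3-en-1-yl)-12-oxododeca-2,6,10-trienoic acid
Conditions: TEMPO (0.1 equiv), PhI(OAc)2 (1.1 equiv), CH2Cl2, rt, 3 h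
Reagents that add atoms: none
Why: Oxoammonium (TEMPO/PhI(OAc)2) oxidation is chemoselective for the primary allylic alcohol, stops at the aldehyde under anhydrous conditions, tolerates the free acid and keeps the (10E)-enal geometry.

**Step 8**
Reactants: 12 (2Z,6E,10E)-6,10-dimethyl-2-(4-methylpent-3-en-1-yl)-12-oxododeca-2,6,10-trienoic acid; 13 2,3-dimethylhydroquinone (2,3-dimethylbenzene-1,4-diol)
Product: 15 (2Z,6E)-9-[(2S)-6-hydroxy-2,7,8-trimethyl-2H-chromen-2-yl]-6-methyl-2-(4-methylpent-3-en-1-yl)nona-2,6-dienoic acid, via ortho-quinone methide 14 (not isolated)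
Conditions: 13 (3 equiv), IDPi (5 mol %; imidodiphosphorimidate from two homochiral 3,3′-bis[3,5-bis(trifluoromethyl)phenyl]-BINOL units with P=N–SO2CF3 groups; the catalyst enantiomer that gives the (S)-chromene is chosen by trial), CH2Cl2/toluene 1:1, slow addition of 12, −20 → 0 °C, Ar, dark
Reagents that add atoms: none
Why: Proposed new method: the confined, strongly acidic chiral Brønsted acid protonates the enal, the equivalent free ortho carbons of 13 attack the carbonyl and water is lost to give ortho-quinone methide 14, which only ever arises on the catalyst and stays hydrogen-bonded/ion-paired in its pocket while the phenolic oxygen closes onto the methyl/alkyl-bearing terminus (oxa-6π electrocyclisation, C–O bond formation inside a chiral contact ion pair), so the counter-anion selects the face and sets C2 as (S), with excess 13 suppressing a second annulation at C5; the closest known reaction types are the racemic thermal or acid/amine-mediated phenol–enal chromenylation and chiral Brønsted-acid-catalysed asymmetric electrocyclisations and ortho-quinone methide captures, not yet shown for a hydroquinone with a β,β-dialkyl enal.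

## Compound list

1 | geranyl acetate, (2E)-3,7-dimethylocta-2,6-dien-1-yl acetate | CC(C)=CCC/C(C)=C/COC(C)=O | starting material
2 | (2E,6E)-8-hydroxy-3,7-dimethylocta-2,6-dien-1-yl acetate | OC/C(C)=C/CC/C(C)=C/COC(C)=O | intermediate
3 | (2E,6E)-8-bromo-3,7-dimethylocta-2,6-dien-1-yl acetate | BrC/C(C)=C/CC/C(C)=C/COC(C)=O | intermediate
4 | N-tert-butylacetaldimine | C/C=N/C(C)(C)C | starting material
5 | (2E,6E)-10-(tert-butylimino)-3,7-dimethyldeca-2,6-dien-1-yl acetate | CC(C)(C)/N=C/CC/C(C)=C/CC/C(C)=C/COC(C)=O | intermediate (not isolated)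
6 | (2E,6E)-3,7-dimethyl-10-oxodeca-2,6-dien-1-yl acetate | O=CCC/C(C)=C/CC/C(C)=C/COC(C)=O | intermediate
7 | methyl bis(2,2,2-trifluoroethyl)phosphonoacetate | COC(=O)CP(=O)(OCC(F)(F)F)OCC(F)(F)F | starting material
8 | 5-bromo-2-methylpent-2-ene | CC(C)=CCCBr | starting material
9 | methyl 2-[bis(2,2,2-trifluoroethoxy)phosphoryl]-6-methylhept-5-enoate (racemic, labile α-carbon) | COC(=O)C(CCC=C(C)C)P(=O)(OCC(F)(F)F)OCC(F)(F)F | intermediate
10 | methyl (2Z,6E,10E)-12-acetoxy-6,10-dimethyl-2-(4-methylpent-3-en-1-yl)dodeca-2,6,10-trienoate | CC(C)=CCC/C(=C/CC/C(C)=C/CC/C(C)=C/COC(C)=O)C(=O)OC | intermediate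
11 | (2Z,6E,10E)-12-hydroxy-6,10-dimethyl-2-(4-methylpent-3-en-1-yl)dodeca-2,6,10-trienoic acid | CC(C)=CCC/C(=C/CC/C(C)=C/CC/C(C)=C/CO)C(=O)O | intermediate
12 | (2Z,6E,10E)-6,10-dimethyl-2-(4-methylpent-3-en-1-yl)-12-oxododeca-2,6,10-trienoic acid | CC(C)=CCC/C(=C/CC/C(C)=C/CC/C(C)=C/C=O)C(=O)O | intermediate
13 | 2,3-dimethylhydroquinone | Cc1c(O)ccc(O)c1C | starting material
14 | ortho-quinone methide: (2Z,6E,10E)-12-(3-hydroxy-4,5-dimethyl-6-oxocyclohexa-2,4-dien-1-ylidene)-6,10-dimethyl-2-(4-methylpent-3-en-1-yl)dodeca-2,6,10-trienoic acid, dienyl chain syn to the ring carbonyl | CC(C)=CCC/C(=C/CC/C(C)=C/CC/C(C)=C/C=C1/C=C(O)C(C)=C(C)C1=O)C(=O)O | intermediate (not isolated)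
15 | (2Z,6E)-9-[(2S)-6-hydroxy-2,7,8-trimethyl-2H-chromen-2-yl]-6-methyl-2-(4-methylpent-3-en-1-yl)nona-2,6-dienoic acid (CNP0158414.2) | CC(C)=CCC/C(=C/CC/C(C)=C/CC[C@@]1(C)C=Cc2cc(O)c(C)c(C)c2O1)C(=O)O | target

## Step count and risks

Total steps: 8. Longest linear sequence: 7 (steps 1, 2, 3, 5, 6, 7, 8); step 4 is the one-step side branch.

**Step 8 (the new asymmetric chromenylation).** The risks are low enantiomeric excess if 14 escapes the catalyst before closing, a second annulation at C5, and slow acid-mediated ring opening of the product. The fallback uses known chemistry and sets out from 12 together with 13. Heating them with PhB(OH)2 and AcOH in toluene under Dean–Stark conditions (the established boronate-templated phenol–enal chromenylation) gives the racemic chromene acid F1. Preparative chiral-phase SFC (amylose tris(3,5-dimethylphenylcarbamate) phase, CO2/MeOH with 0.1% HCO2H) then separates the enantiomers, and the (S)-enantiomer rejoins the route at 15.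

**Step 3 (aza-enolate alkylation next to an allylic acetate).** The risks are acyl transfer from the acetate to the lithiated imine and some SN2′ attack. The fallback sets out from 3. Copper-catalysed sp3–sp3 cross-coupling with commercial (1,3-dioxolan-2-ylmethyl)magnesium bromide (Li2CuCl4 3 mol %, THF, −78 → −20 °C) exploits the much higher reactivity of the allylic bromide over the acetate and gives the dioxolane acetal F2. Hydrolysis of the acetal with 2 M HCl in THF at rt comes back to the route at 6.

**Step 4 (alkylation of the trifluoroethyl phosphonate).** The risks are sluggish conversion, dialkylation and loss of the base-sensitive trifluoroethyl esters. The fallback sets out from 8 and builds the carbon skeleton on a robust phosphonate before installing the fluorinated esters. Alkylation of sodium trimethyl phosphonoacetate with 8 (NaH, DMSO, 50 °C) gives the dimethyl phosphonate F3. TMSBr with 2,6-lutidine in CH2Cl2 converts it into the bis(trimethylsilyl) phosphonate F4. (COCl)2 with catalytic DMF gives the phosphonic dichloride F5, and CF3CH2OH with i-Pr2NEt in toluene comes back to the route at 9.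

## Further compounds

F1 | step 8 | racemic (2Z,6E)-9-(6-hydroxy-2,7,8-trimethyl-2H-chromen-2-yl)-6-methyl-2-(4-methylpent-3-en-1-yl)nona-2,6-dienoic acid | CC(C)=CCC/C(=C/CC/C(C)=C/CCC1(C)C=Cc2cc(O)c(C)c(C)c2O1)C(=O)O
F2 | step 3 | (2E,6E)-9-(1,3-dioxolan-2-yl)-3,7-dimethylnona-2,6-dien-1-yl acetate | O1CCOC1CC/C(C)=C/CC/C(C)=C/COC(C)=O
F3 | step 4 | methyl 2-(dimethoxyphosphoryl)-6-methylhept-5-enoate (racemic) | COC(=O)C(CCC=C(C)C)P(=O)(OC)OC
F4 | step 4 | methyl 2-[bis(trimethylsilyloxy)phosphoryl]-6-methylhept-5-enoate (racemic) | COC(=O)C(CCC=C(C)C)P(=O)(O[Si](C)(C)C)O[Si](C)(C)C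
F5 | step 4 | methyl 2-(dichlorophosphoryl)-6-methylhept-5-enoate (racemic) | COC(=O)C(CCC=C(C)C)P(=O)(Cl)Cl
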